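## Retrosynthetic overview

- The target comes from its di-O-benzyl ether, which comes from a C2-symmetric di-O-benzyl bridgehead diol by removing one of its two equivalent tertiary OH groups (cyclic thionocarbonate, tin hydride).
- That diol, with both tetrahydrofuran rings and all four stereocentres, comes from an achiral (E,E)-2,3-bis(arylidene)butane-1,4-diol in one flask: twofold Sharpless epoxidation, then crisscross double 5-endo epoxide opening.
- The dienediol comes from the bis(arylidene)succinic acid (alane reduction), made by twofold Stobbe condensation of O-benzylvanillin with diethyl succinate.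
- Ring order: no ring before the key step; ring A (O3–C2 bond) and ring B (O7–C6 bond) close one after the other in the same operation; none afterwards.

Assumption: O-benzylvanillin, diethyl succinate and D-(−)-diisopropyl tartrate are taken as inexpensive catalogue chemicals; locants follow 3,7-dioxabicyclo[3.3.0]octane numbering (C1 bears OH, C2 and C6 bear the aryl groups, C5 bears H).

## Route

Step 1
Reactants: 1 4-(benzyloxy)-3-methoxybenzaldehyde (2.2 equiv); 2 diethyl succinate
Product: 4 (2E,3E)-2,3-bis{[4-(benzyloxy)-3-methoxyphenyl]methylidene}butanedioic acid, via half-ester 3 (not isolated)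
Conditions: NaOEt (4 equiv), EtOH, reflux; then aq. HCl
Reagents that add atoms: none
Why: Twofold Stobbe condensation, in which each aldol alkoxide lactonises onto the neighbouring ester and E1cB opening of the paraconate turns that ester into a carboxylate, so both esters are consumed and the thermodynamically preferred E,E-diacid (aryl trans to its carboxyl) results without any stereocentre.

Step 2
Reactants: 4 (2E,3E)-2,3-bis{[4-(benzyloxy)-3-methoxyphenyl]methylidene}butanedioic acid
Product: 5 (2E,3E)-2,3-bis{[4-(benzyloxy)-3-methoxyphenyl]methylidene}butane-1,4-diol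
Conditions: AlH3 (from LiAlH4, AlCl3 3:1), THF, 0 °C; then H2O, aq. NaOH
Reagents that add atoms: none
Why: Alane reduction of carboxylic acids is a pure 1,2-hydride addition, so both acids become primary allylic alcohols while the two aryl-conjugated E alkenes and the benzyl ethers are untouched.

Step 3
Reactants: 5 (2E,3E)-2,3-bis{[4-(benzyloxy)-3-methoxyphenyl]methylidene}butane-1,4-diol
Product: 9 (1R,2S,5R,6S)-2,6-bis[4-(benzyloxy)-3-methoxyphenyl]-3,7-dioxabicyclo[3.3.0]octane-1,5-diol, via monoepoxide 6 (not isolated), via bisepoxide 7 (not isolated), via spiro-epoxide 8 (not isolated)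
Conditions: Ti(OiPr)4 (30 mol%), D-(−)-diisopropyl tartrate (36 mol%), t-BuOOH (3 equiv, isooctane), 4 Å MS, CH2Cl2, −25 °C; then CSA (10 mol%), −25 to 0 °C
Reagents that add atoms: tert-butyl hydroperoxide CC(C)(C)OO
Why: Proposed new method: a twofold Sharpless asymmetric epoxidation in which the D-(−)-tartrate titanium catalyst delivers oxygen to the same enantioface of the two homotopic 2-substituted cinnamyl alcohol units (closest known reaction: Sharpless epoxidation of (E)-2-methyl-3-phenylprop-2-en-1-ol), followed by acid-triggered crisscross 5-endo opening of each epoxide at its p-alkoxybenzylic carbon by the CH2OH group of the other half with inversion (closest known reactions: acid- or titanium-promoted cyclisation of 4-aryl-3,4-epoxybutan-1-ols to 2-aryl-3-hydroxytetrahydrofurans and the quinone-methide ring closures of furofuran lignans), so that the retained epoxide C–O bonds fix C1 and C5 as R, the inverted benzylic carbons become C2 and C6 S with aryl exo, the cis ring fusion follows from the homochiral bis-epoxide, and the minor heterochiral bis-epoxide cannot close the second ring, which raises the enantiomeric purity.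

Step 4
Reactants: 9 (1R,2S,5R,6S)-2,6-bis[4-(benzyloxy)-3-methoxyphenyl]-3,7-dioxabicyclo[3.3.0]octane-1,5-diol
Product: 10 cyclic 1,5-O,O'-thiocarbonate of 9 (1,3-dioxolane-2-thione fused across the C1–C5 bond; configuration as in 9)
Conditions: 1,1'-thiocarbonyldiimidazole, DMAP (cat.), toluene, 110 °C
Reagents that add atoms: 1,1'-thiocarbonyldiimidazole S=C(n1ccnc1)n1ccnc1
Why: Corey–Winter-type thionocarbonate formation works because the ring fusion holds the two bridgehead hydroxyls cis and eclipsed, ideal for a five-membered cyclic thiocarbonate, and no stereocentre is touched.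

Step 5
Reactants: 10 cyclic 1,5-O,O'-thiocarbonate of 9
Product: 12 (1R,2S,5S,6R)-2,6-bis[4-(benzyloxy)-3-methoxyphenyl]-3,7-dioxabicyclo[3.3.0]octan-1-ol, via stannyl thiolcarbonate 11 (not isolated)
Conditions: Bu3SnH (3 equiv), AIBN (cat.), toluene, 110 °C; then NaOH, MeOH/H2O, rt
Reagents that add atoms: none
Why: Barton-type radical deoxygenation of a cyclic thionocarbonate, in which the stannyl radical adds to sulfur, β-scission of either of the two symmetry-equivalent C–O bonds gives the tertiary bridgehead radical, this radical can only accept hydrogen on the convex face so the cis fusion is kept and C5 becomes S, and hydrolysis of the remaining stannyl thiolcarbonate frees the C1 hydroxyl.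

Step 6
Reactants: 12 (1R,2S,5S,6R)-2,6-bis[4-(benzyloxy)-3-methoxyphenyl]-3,7-dioxabicyclo[3.3.0]octan-1-ol
Product: 13 (1R,2S,5S,6R)-2,6-bis(4-hydroxy-3-methoxyphenyl)-3,7-dioxabicyclo[3.3.0]octan-1-ol (CNP0138682.6)
Conditions: H2 (1 atm), Pd/C, EtOAc/MeOH, rt, stopped at full debenzylation
Reagents that add atoms: none
Why: Catalytic hydrogenolysis cleaves the two aryl benzyl ethers faster than the dialkyl benzylic C–O bonds of the furofuran under neutral conditions, and no stereocentre is involved.

## Compound list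

1 | 4-(benzyloxy)-3-methoxybenzaldehyde | O=Cc1ccc(OCc2ccccc2)c(OC)c1 | starting material
2 | diethyl succinate | CCOC(=O)CCC(=O)OCC | starting material
3 | (3E)-4-[4-(benzyloxy)-3-methoxyphenyl]-3-(ethoxycarbonyl)but-3-enoic acid | CCOC(=O)/C(=C/c1ccc(OCc2ccccc2)c(OC)c1)CC(=O)O | intermediate
4 | (2E,3E)-2,3-bis{[4-(benzyloxy)-3-methoxyphenyl]methylidene}butanedioic acid | COc1cc(/C=C(/C(=O)O)\C(C(=O)O)=C/c2ccc(OCc3ccccc3)c(OC)c2)ccc1OCc1ccccc1 | intermediate
5 | (2E,3E)-2,3-bis{[4-(benzyloxy)-3-methoxyphenyl]methylidene}butane-1,4-diol | COc1cc(/C=C(/CO)\C(CO)=C/c2ccc(OCc3ccccc3)c(OC)c2)ccc1OCc1ccccc1 | intermediate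
6 | {(2R,3R)-3-[4-(benzyloxy)-3-methoxyphenyl]-2-[(1Z)-1-[4-(benzyloxy)-3-methoxyphenyl]-3-hydroxyprop-1-en-2-yl]oxiran-2-yl}methanol | OC[C@]1(O[C@@H]1c2ccc(OCc3ccccc3)c(OC)c2)\C(CO)=C/c4ccc(OCc5ccccc5)c(OC)c4 | intermediate
7 | [(2R,2'R,3R,3'R)-3,3'-bis[4-(benzyloxy)-3-methoxyphenyl]-2,2'-bioxirane-2,2'-diyl]dimethanol | OC[C@]1(O[C@@H]1c2ccc(OCc3ccccc3)c(OC)c2)[C@]4(CO)O[C@@H]4c5ccc(OCc6ccccc6)c(OC)c5 | intermediate
8 | (2R,3R,6S,7R)-2,6-bis[4-(benzyloxy)-3-methoxyphenyl]-7-(hydroxymethyl)-1,5-dioxaspiro[2.4]heptan-7-ol | OC[C@@]1(O)[C@H](c2ccc(OCc3ccccc3)c(OC)c2)OC[C@]14O[C@@H]4c5ccc(OCc6ccccc6)c(OC)c5 | intermediate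
9 | (1R,2S,5R,6S)-2,6-bis[4-(benzyloxy)-3-methoxyphenyl]-3,7-dioxabicyclo[3.3.0]octane-1,5-diol | COc1cc([C@@H]2OC[C@@]3(O)[C@H](c4ccc(OCc5ccccc5)c(OC)c4)OC[C@@]23O)ccc1OCc1ccccc1 | intermediate
10 | cyclic 1,5-O,O'-thiocarbonate of 9 (configuration as in 9) | COc1cc([C@@H]2OC[C@@]3(O4)[C@H](c5ccc(OCc6ccccc6)c(OC)c5)OC[C@@]23OC4=S)ccc1OCc1ccccc1 | intermediate
11 | O-[(1R,2S,5S,6R)-2,6-bis[4-(benzyloxy)-3-methoxyphenyl]-3,7-dioxabicyclo[3.3.0]octan-1-yl] S-(tributylstannyl) thiocarbonate | COc1cc([C@@H]2OC[C@@]3(OC(=O)S[Sn](CCCC)(CCCC)CCCC)[C@H](c4ccc(OCc5ccccc5)c(OC)c4)OC[C@@H]23)ccc1OCc1ccccc1 | intermediate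
12 | (1R,2S,5S,6R)-2,6-bis[4-(benzyloxy)-3-methoxyphenyl]-3,7-dioxabicyclo[3.3.0]octan-1-ol | COc1cc([C@@H]2OC[C@@]3(O)[C@H](c4ccc(OCc5ccccc5)c(OC)c4)OC[C@@H]23)ccc1OCc1ccccc1 | intermediate
13 | (1R,2S,5S,6R)-2,6-bis(4-hydroxy-3-methoxyphenyl)-3,7-dioxabicyclo[3.3.0]octan-1-ol | COc1cc([C@@H]2OC[C@@]3(O)[C@H](c4ccc(O)c(OC)c4)OC[C@@H]23)ccc1O | target

## Step count and risks

Total step count: 6. Longest linear sequence: 6 (fully linear from 1 and 2).

Steps most likely to fail, with fallbacks:

Step 3 is the riskiest. The first epoxide may cyclise before the second alkene is epoxidised, leaving a tertiary allylic alcohol that the tartrate catalyst epoxidises poorly. The p-alkoxybenzyl cation may also undergo semipinacol shift, or lose configuration at C2/C6. The fallback sets out from 5. A single Sharpless epoxidation (Ti(OiPr)4 1.0 equiv, D-(−)-diisopropyl tartrate 1.2 equiv, t-BuOOH 1.1 equiv, CH2Cl2, −20 °C) is run so that the titanium alkoxide opens the electron-rich epoxide in the flask. This gives the monocyclic ene-diol (2S,3R,4Z)-2-[4-(benzyloxy)-3-methoxyphenyl]-4-{[4-(benzyloxy)-3-methoxyphenyl]methylidene}-3-(hydroxymethyl)oxolan-3-ol F1. Brønsted acid must be avoided for the second closure, because the tertiary allylic alcohol of this compound ionises faster than the styrene is protonated. The second ring is instead closed by cobalt-hydride hydrogen-atom-transfer hydroalkoxylation: Co(salen) (C16H14CoN2O2, divalent cobalt) as catalyst, N-fluoro-2,4,6-trimethylpyridinium triflate, 1,1,3,3-tetramethyldisiloxane, PhCF3, rt. Reversible hydrogen delivery to C5 is productive only on the face that allows the cis-fused ring, and the benzylic cation is trapped by the primary hydroxyl with aryl exo. This comes back to the route at 12 and bypasses 9, 10 and 11.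

Step 1 is next. The second condensation has to occur on a half-ester carboxylate and can be slow, and E/Z mixtures may form. The fallback sets out from 1. Wittig olefination with ethyl bromo(triphenyl-λ5-phosphanylidene)acetate gives ethyl (2Z)-2-bromo-3-[4-(benzyloxy)-3-methoxyphenyl]prop-2-enoate F2. Reductive homocoupling with retention of alkene geometry (NiCl2(PPh3)2, Zn, Et4NI, THF, 50 °C; zerovalent nickel formed in the flask) gives diethyl (2E,3E)-2,3-bis{[4-(benzyloxy)-3-methoxyphenyl]methylidene}butanedioate F3. Reduction with i-Bu2AlH (CH2Cl2, −78 °C) comes back to the route at 5.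

Step 5 is third. The strained propellane thionocarbonate may fragment twice to the bridgehead alkene, or react sluggishly. The fallback sets out from 9. One of the two equivalent tertiary hydroxyls is acylated with methyl chlorooxoacetate (pyridine, DMAP, CH2Cl2, 0 °C) to give methyl (1R,2S,5R,6S)-2,6-bis[4-(benzyloxy)-3-methoxyphenyl]-5-hydroxy-3,7-dioxabicyclo[3.3.0]octan-1-yl oxalate F4. Its tertiary oxalate is cleaved by Bu3SnH/AIBN (toluene, 110 °C) to the same bridgehead radical, now with only a hydroxyl in the β position, and hydrogen transfer on the convex face comes back to the route at 12.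

## Further compounds

F1 | step 3 | (2S,3R,4Z)-2-[4-(benzyloxy)-3-methoxyphenyl]-4-{[4-(benzyloxy)-3-methoxyphenyl]methylidene}-3-(hydroxymethyl)oxolan-3-ol | OC[C@@]1(O)[C@H](c2ccc(OCc3ccccc3)c(OC)c2)OC/C1=C/c4ccc(OCc5ccccc5)c(OC)c4
F2 | step 1 | ethyl (2Z)-2-bromo-3-[4-(benzyloxy)-3-methoxyphenyl]prop-2-enoate | CCOC(=O)/C(Br)=C/c1ccc(OCc2ccccc2)c(OC)c1
F3 | step 1 | diethyl (2E,3E)-2,3-bis{[4-(benzyloxy)-3-methoxyphenyl]methylidene}butanedioate | COc1cc(/C=C(/C(=O)OCC)\C(C(=O)OCC)=C/c2ccc(OCc3ccccc3)c(OC)c2)ccc1OCc1ccccc1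
F4 | step 5 | methyl (1R,2S,5R,6S)-2,6-bis[4-(benzyloxy)-3-methoxyphenyl]-5-hydroxy-3,7-dioxabicyclo[3.3.0]octan-1-yl oxalate | COc1cc([C@@H]2OC[C@@]3(O)[C@H](c4ccc(OCc5ccccc5)c(OC)c4)OC[C@@]23OC(=O)C(=O)OC)ccc1OCc1ccccc1
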